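The β-aryloxy ketone O1–C2–C3–C4(=O)–C4a of ring C is cut at O1–C2 and C4–C4a. This exposes it as the union of a phenol (O1 and the ortho carbon C4a of ring A) with a 1,3-dielectrophile. The dielectrophile is an enantiopure (R)-4-aryl-β-lactone: its alkyl carbon becomes C2 and its acyl carbon becomes C4. In one flask the phenoxide of a symmetrical 3,5-bis(methoxymethoxy)-4-prenylphenol opens the lactone at the benzylic carbon with inversion, fixing 2S, and trifluoroacetic anhydride closes the resulting carboxylate onto ring A. Acidic removal of two acetals and one carbonate then gives the target.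

Key step: step 7

Assumption: the target is the (2S) enantiomer, as the SMILES specifies (priorities at C2: O1 > aryl > C3 > H).
Assumption: O-trimethylsilylquinine is taken as the pseudoenantiomer that delivers the (4R)-lactone in step 6; if the sense proves opposite, O-trimethylsilylquinidine is used instead.
Abbreviations: prenyl = 3-methylbut-2-en-1-yl, MOM = methoxymethyl, Boc = tert-butoxycarbonyl.

Step 1
Reactants: 1 resorcinol
Product: 2 1,3-bis(methoxymethoxy)benzene
Conditions: MOMCl, i-Pr2NEt, CH2Cl2, 0 °C → rt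
Reagents that add atoms: chloromethyl methyl ether, COCCl
Why: Double Williamson-type O-alkylation with the α-chloro ether masks both hydroxyls as MOM acetals, which later direct the lithiation and leave under mild acid.

Step 2
Reactants: 2 1,3-bis(methoxymethoxy)benzene
Product: 4 1,3-bis(methoxymethoxy)-2-(3-methylbut-2-en-1-yl)benzene, via aryllithium 3 (not isolated)
Conditions: n-BuLi, THF, 0 °C → rt; then CuI (10 mol%), prenyl bromide, −78 °C → rt
Reagents that add atoms: prenyl bromide (1-bromo-3-methylbut-2-ene), CC(C)=CCBr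
Why: Directed ortho-metalation places lithium only at C2 between the two coordinating MOM oxygens, and copper-catalysed substitution at the primary carbon of prenyl bromide should give the linear prenyl arene.

Step 3
Reactants: 4 1,3-bis(methoxymethoxy)-2-(3-methylbut-2-en-1-yl)benzene
Product: 6 3,5-bis(methoxymethoxy)-4-(3-methylbut-2-en-1-yl)phenol, via arylboronate 5 (not isolated)
Conditions: [Ir(OMe)(cod)]2 (1.5 mol%), 4,4'-di-tert-butyl-2,2'-bipyridine (3 mol%), B2pin2 (0.6 equiv), THF, 80 °C; then 30% aq. H2O2, aq. NaOH, 0 °C → rt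
Reagents that add atoms: hydrogen peroxide, OO
Why: Sterically controlled iridium-catalysed aromatic C–H borylation should take the one ring C–H without an ortho substituent (para to the prenyl group), and oxidation of the C–B bond in the same flask gives the phenol with both flanking oxygens still protected.

Step 4
Reactants: 7 4-hydroxybenzaldehyde
Product: 8 4-hydroxy-3-(3-methylbut-2-en-1-yl)benzaldehyde
Conditions: prenyl bromide, 10% aq. KOH, rt
Reagents that add atoms: prenyl bromide (1-bromo-3-methylbut-2-ene), CC(C)=CCBr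
Why: Phenoxide ortho-C-alkylation in water, where hydrogen bonding to the oxygen favours C- over O-allylation; the para position is blocked by the formyl group.

Step 5
Reactants: 8 4-hydroxy-3-(3-methylbut-2-en-1-yl)benzaldehyde
Product: 9 tert-butyl 4-formyl-2-(3-methylbut-2-en-1-yl)phenyl carbonate
Conditions: Boc2O, DMAP (5 mol%), MeCN, rt
Reagents that add atoms: di-tert-butyl dicarbonate, CC(C)(C)OC(=O)OC(=O)OC(C)(C)C
Why: DMAP-catalysed O-acylation gives the aryl tert-butyl carbonate, which makes the para oxygen non-donating (needed for clean SN2 at the future C2) and is later cleaved by the same acid as the MOM ethers.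

Step 6
Reactants: 9 tert-butyl 4-formyl-2-(3-methylbut-2-en-1-yl)phenyl carbonate
Product: 10 tert-butyl 2-(3-methylbut-2-en-1-yl)-4-[(2R)-4-oxooxetan-2-yl]phenyl carbonate (the (4R)-4-aryloxetan-2-one)
Conditions: AcCl (slow addition), i-Pr2NEt, O-trimethylsilylquinine (10 mol%), LiClO4, CH2Cl2–Et2O, −78 °C
Reagents that add atoms: acetyl chloride, CC(=O)Cl
Why: Catalytic asymmetric acyl halide–aldehyde cyclocondensation (formal ketene–aldehyde [2+2] cycloaddition): the ammonium enolate from in situ ketene and the alkaloid adds to one face of the LiClO4-activated aldehyde and the aldolate lactonises, so the 4R centre is set by the catalyst.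

Step 7
Reactants: 6 3,5-bis(methoxymethoxy)-4-(3-methylbut-2-en-1-yl)phenol; 10 tert-butyl 2-(3-methylbut-2-en-1-yl)-4-[(2R)-4-oxooxetan-2-yl]phenyl carbonate
Product: 14 tert-butyl 4-[(2S)-5,7-bis(methoxymethoxy)-6-(3-methylbut-2-en-1-yl)-4-oxo-3,4-dihydro-2H-chromen-2-yl]-2-(3-methylbut-2-en-1-yl)phenyl carbonate, via sodium phenoxide 11 (not isolated), via sodium carboxylate 12 (not isolated), via mixed anhydride 13 (not isolated)
Conditions: 6, NaH (1.0 equiv), 15-crown-5, THF, 0 °C; add 10, 0 → 40 °C; then (CF3CO)2O, 0 °C → rt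
Reagents that add atoms: none
Why: The pre-formed phenoxide 11 attacks the benzylic C4 of the strained lactone with alkyl–oxygen fission (SN2, inversion), which forms O1–C2 and converts 4R into the 3S carboxylate 12; the only stereocentre of the target is therefore set by stereospecific transfer from the lactone. Trifluoroacetic anhydride then converts 12 into the mixed anhydride 13, whose acyl carbon is attacked by the ring carbon next to the ether oxygen (intramolecular Friedel–Crafts acylation, 6-exo-trig closure of ring C), which forms C4–C4a. The closest known chemistry is the classical two-stage chroman-4-one synthesis, in which a phenoxide opens a β-lactone and the 3-aryloxypropanoic acid is then cycliacylated; here both stages run in one flask on an enantiopure 4-aryl lactone. Alkyl attack must win over acyl attack: acyl attack should only give an aryl ester alkoxide that relactonises, whereas benzylic substitution is irreversible, and the electron-withdrawing carbonate on ring B suppresses ionisation at C2 in both stages so that configuration is kept. Regiochemistry needs no control, because the two positions ortho to the ether oxygen of the symmetrical phenol are equivalent and the para position carries the prenyl group, which also fixes the 6-prenyl pattern.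

Step 8
Reactants: 14 tert-butyl 4-[(2S)-5,7-bis(methoxymethoxy)-6-(3-methylbut-2-en-1-yl)-4-oxo-3,4-dihydro-2H-chromen-2-yl]-2-(3-methylbut-2-en-1-yl)phenyl carbonate
Product: 15 (2S)-5,7-dihydroxy-2-[4-hydroxy-3-(3-methylbut-2-en-1-yl)phenyl]-6-(3-methylbut-2-en-1-yl)-2,3-dihydro-4H-chromen-4-one
Conditions: 3 M HCl, MeOH, 40 °C
Reagents that add atoms: none
Why: Acid-catalysed acetal exchange with methanol removes both MOM ethers and acidolysis removes the tert-butyl carbonate in one operation; acid is chosen because base would open ring C by a retro-oxa-Michael reaction and racemise C2, while the prenyl groups should tolerate dilute acid at this temperature.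

Compound list
1 | resorcinol (benzene-1,3-diol) | Oc1cccc(O)c1 | starting material
2 | 1,3-bis(methoxymethoxy)benzene | COCOc1cccc(OCOC)c1 | intermediate
3 | [2,6-bis(methoxymethoxy)phenyl]lithium (not isolated) | [Li]c1c(OCOC)cccc1OCOC | intermediate
4 | 1,3-bis(methoxymethoxy)-2-(3-methylbut-2-en-1-yl)benzene | CC(C)=CCc1c(OCOC)cccc1OCOC | intermediate
5 | 2-[3,5-bis(methoxymethoxy)-4-(3-methylbut-2-en-1-yl)phenyl]-4,4,5,5-tetramethyl-1,3,2-dioxaborolane (not isolated) | CC(C)=CCc1c(OCOC)cc(B2OC(C)(C)C(C)(C)O2)cc1OCOC | intermediate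
6 | 3,5-bis(methoxymethoxy)-4-(3-methylbut-2-en-1-yl)phenol | CC(C)=CCc1c(OCOC)cc(O)cc1OCOC | intermediate
7 | 4-hydroxybenzaldehyde | O=Cc1ccc(O)cc1 | starting material
8 | 4-hydroxy-3-(3-methylbut-2-en-1-yl)benzaldehyde | CC(C)=CCc1cc(C=O)ccc1O | intermediate
9 | tert-butyl 4-formyl-2-(3-methylbut-2-en-1-yl)phenyl carbonate | CC(C)=CCc1cc(C=O)ccc1OC(=O)OC(C)(C)C | intermediate
10 | tert-butyl 2-(3-methylbut-2-en-1-yl)-4-[(2R)-4-oxooxetan-2-yl]phenyl carbonate | CC(C)=CCc1cc([C@H]2CC(=O)O2)ccc1OC(=O)OC(C)(C)C | intermediate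
11 | sodium 3,5-bis(methoxymethoxy)-4-(3-methylbut-2-en-1-yl)phenoxide (not isolated) | CC(C)=CCc1c(OCOC)cc([O-])cc1OCOC.[Na+] | intermediate
12 | sodium (3S)-3-[3,5-bis(methoxymethoxy)-4-(3-methylbut-2-en-1-yl)phenoxy]-3-{4-[(tert-butoxycarbonyl)oxy]-3-(3-methylbut-2-en-1-yl)phenyl}propanoate (not isolated) | CC(C)=CCc1cc([C@H](CC(=O)[O-])Oc2cc(OCOC)c(CC=C(C)C)c(OCOC)c2)ccc1OC(=O)OC(C)(C)C.[Na+] | intermediate
13 | (3S)-3-[3,5-bis(methoxymethoxy)-4-(3-methylbut-2-en-1-yl)phenoxy]-3-{4-[(tert-butoxycarbonyl)oxy]-3-(3-methylbut-2-en-1-yl)phenyl}propanoic trifluoroacetic anhydride (not isolated) | CC(C)=CCc1cc([C@H](CC(=O)OC(=O)C(F)(F)F)Oc2cc(OCOC)c(CC=C(C)C)c(OCOC)c2)ccc1OC(=O)OC(C)(C)C | intermediate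
14 | tert-butyl 4-[(2S)-5,7-bis(methoxymethoxy)-6-(3-methylbut-2-en-1-yl)-4-oxo-3,4-dihydro-2H-chromen-2-yl]-2-(3-methylbut-2-en-1-yl)phenyl carbonate | CC(C)=CCc1cc([C@@H]2CC(=O)c3c(cc(OCOC)c(CC=C(C)C)c3OCOC)O2)ccc1OC(=O)OC(C)(C)C | intermediate
15 | (2S)-5,7-dihydroxy-2-[4-hydroxy-3-(3-methylbut-2-en-1-yl)phenyl]-6-(3-methylbut-2-en-1-yl)-2,3-dihydro-4H-chromen-4-one | CC(C)=CCc1cc([C@@H]2CC(=O)c3c(cc(O)c(CC=C(C)C)c3O)O2)ccc1O | target

Total step count: 8.
Longest linear sequence: 5 steps (steps 4, 5, 6, 7, 8; the ring A branch, steps 1, 2, 3, 7, 8, is equally long).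

Steps most likely to fail

Step 7 (key step). The phenoxide may attack the lactone carbonyl and the resulting aldolate may eliminate to the cinnamate. The carbonate may also migrate to the phenoxide, or the benzylic centre may ionise in part so that configuration is eroded. The fallback forms the same two bonds in separate, isolated stages by Mitsunobu chemistry. It sets out from 10 and 6. Acyl–oxygen alcoholysis of 10 with allyl alcohol (K2CO3 cat., 0 °C) should give allyl (3R)-3-{4-[(tert-butoxycarbonyl)oxy]-3-prenylphenyl}-3-hydroxypropanoate F1 with the centre untouched. Mitsunobu etherification of F1 with 6 (PPh3, DIAD, toluene, 0 °C) should give, with inversion, allyl (3S)-3-[3,5-bis(methoxymethoxy)-4-prenylphenoxy]-3-{4-[(tert-butoxycarbonyl)oxy]-3-prenylphenyl}propanoate F2. Deallylation (Pd(PPh3)4, morpholine, THF) should give the corresponding (3S)-propanoic acid F3. Cycliacylation of F3 with (CF3CO)2O in CH2Cl2 at 0 °C comes back to the route at 14.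

Step 6. An aromatic aldehyde is a weaker partner for the ammonium enolate than an aliphatic one, so conversion and facial selectivity may be low while ketene dimerisation takes over. The fallback replaces the cycloaddition by an aldol reaction followed by lactonisation and sets out from 9. A Mukaiyama aldol reaction with 1-(tert-butylthio)-1-(trimethylsilyloxy)ethene, catalysed by BINOL and Ti(O-i-Pr)4 (the BINOL antipode that gives the 3R adduct), should give S-tert-butyl (3R)-3-{4-[(tert-butoxycarbonyl)oxy]-3-prenylphenyl}-3-[(trimethylsilyl)oxy]propanethioate F4. Desilylation with 1 M HCl in THF should give S-tert-butyl (3R)-3-{4-[(tert-butoxycarbonyl)oxy]-3-prenylphenyl}-3-hydroxypropanethioate F5. Thiophilic activation with Hg(O2CCF3)2 in MeCN should close the lactone with retention at the carbinol carbon and comes back to the route at 10.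

Step 3. The iridium boryl hydride species and the HBpin formed may hydroborate or isomerise the trisubstituted alkene, which would consume the prenyl group. The fallback installs the oxygen before the prenyl group and sets out from 2. Borylation of 2 under the same catalyst gives 2-[3,5-bis(methoxymethoxy)phenyl]-4,4,5,5-tetramethyl-1,3,2-dioxaborolane F6, which is oxidised in the flask (aq. H2O2, NaOH) to 3,5-bis(methoxymethoxy)phenol F7. Silylation (i-Pr3SiCl, imidazole, DMF) gives [3,5-bis(methoxymethoxy)phenoxy]triisopropylsilane F8. Lithiation with n-BuLi in THF at 0 °C takes place between the two MOM groups and gives [2,6-bis(methoxymethoxy)-4-(triisopropylsilyloxy)phenyl]lithium F9. Alkylation with prenyl bromide (CuI cat.) gives [3,5-bis(methoxymethoxy)-4-prenylphenoxy]triisopropylsilane F10. Desilylation with Bu4NF in THF comes back to the route at 6.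

Further compounds
F1 | step 7 | allyl (3R)-3-{4-[(tert-butoxycarbonyl)oxy]-3-(3-methylbut-2-en-1-yl)phenyl}-3-hydroxypropanoate | CC(C)=CCc1cc([C@H](O)CC(=O)OCC=C)ccc1OC(=O)OC(C)(C)C
F2 | step 7 | allyl (3S)-3-[3,5-bis(methoxymethoxy)-4-(3-methylbut-2-en-1-yl)phenoxy]-3-{4-[(tert-butoxycarbonyl)oxy]-3-(3-methylbut-2-en-1-yl)phenyl}propanoate | CC(C)=CCc1cc([C@H](CC(=O)OCC=C)Oc2cc(OCOC)c(CC=C(C)C)c(OCOC)c2)ccc1OC(=O)OC(C)(C)C
F3 | step 7 | (3S)-3-[3,5-bis(methoxymethoxy)-4-(3-methylbut-2-en-1-yl)phenoxy]-3-{4-[(tert-butoxycarbonyl)oxy]-3-(3-methylbut-2-en-1-yl)phenyl}propanoic acid | CC(C)=CCc1cc([C@H](CC(=O)O)Oc2cc(OCOC)c(CC=C(C)C)c(OCOC)c2)ccc1OC(=O)OC(C)(C)C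
F4 | step 6 | S-tert-butyl (3R)-3-{4-[(tert-butoxycarbonyl)oxy]-3-(3-methylbut-2-en-1-yl)phenyl}-3-[(trimethylsilyl)oxy]propanethioate | CC(C)=CCc1cc([C@H](O[Si](C)(C)C)CC(=O)SC(C)(C)C)ccc1OC(=O)OC(C)(C)C
F5 | step 6 | S-tert-butyl (3R)-3-{4-[(tert-butoxycarbonyl)oxy]-3-(3-methylbut-2-en-1-yl)phenyl}-3-hydroxypropanethioate | CC(C)=CCc1cc([C@H](O)CC(=O)SC(C)(C)C)ccc1OC(=O)OC(C)(C)C
F6 | step 3 | 2-[3,5-bis(methoxymethoxy)phenyl]-4,4,5,5-tetramethyl-1,3,2-dioxaborolane | COCOc1cc(B2OC(C)(C)C(C)(C)O2)cc(OCOC)c1
F7 | step 3 | 3,5-bis(methoxymethoxy)phenol | COCOc1cc(O)cc(OCOC)c1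
F8 | step 3 | [3,5-bis(methoxymethoxy)phenoxy]triisopropylsilane | COCOc1cc(O[Si](C(C)C)(C(C)C)C(C)C)cc(OCOC)c1
F9 | step 3 | [2,6-bis(methoxymethoxy)-4-(triisopropylsilyloxy)phenyl]lithium | [Li]c1c(OCOC)cc(O[Si](C(C)C)(C(C)C)C(C)C)cc1OCOC
F10 | step 3 | [3,5-bis(methoxymethoxy)-4-(3-methylbut-2-en-1-yl)phenoxy]triisopropylsilane | CC(C)=CCc1c(OCOC)cc(O[Si](C(C)C)(C(C)C)C(C)C)cc1OCOC
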